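**Strategy**

The pyranone ring is read as a masked α-formyl ketone: spiro carbon C3, benzylic to the dimethoxy B-ring inside the cyclobutene, lies between carbonyl C4 and oxymethylene C2. The precursor is an enantioenriched spiro α,β-epoxy ketone in which the 2,4,6-trimethoxybenzoyl group still sits on the future C2. In one flask, BF3 opens the benzylic C3–O bond, the aroyl group shifts from C2 to C3 with inversion (C3–C4 bond, quaternary stereocentre), then BCl3 removes one ortho methyl group by chelation and the freed phenol oxygen closes on the new formyl carbon (O1–C2 bond). Ionic reduction of the lactol ends the route.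

Key step: step 5

Remark on the chemistry: the text uses chromanone numbering (O1, C2, C3 = spiro carbon, C4 = carbonyl; A-ring = chromanone arene; B-ring = arene fused to the cyclobutene). C3 is the same atom as C7 of the bicyclo[4.2.0]octatriene names. By CIP analysis the spiro carbon of the target is S. The chiral ketone of step 3 is a catalyst and is not counted as a route compound.

**Step 1**
Reactants: 1 1-bromo-2,3-dimethoxybenzene; 2 1,1-diethoxyethene
Product: 5 4,5-dimethoxybicyclo[4.2.0]octa-1,3,5-trien-7-one (5,6-dimethoxybenzocyclobutenone), via 3,4-dimethoxybenzyne 3 (not isolated), via diethyl acetal 4 (not isolated)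
Conditions: NaNH2 (2.5 equiv), 2 (2 equiv), THF, reflux; then 1 M HCl, THF–H2O, rt
Reagents that add atoms: water, O
Why: Aryne–ketene acetal [2+2] cycloaddition in which the nucleophilic CH2 terminus of 2 adds to the aryne carbon remote from the methoxy group, so the acetal carbon ends up next to the methoxy-bearing carbon, and mild acid hydrolysis unmasks the ketone without creating a stereocentre.

**Step 2**
Reactants: 5 4,5-dimethoxybicyclo[4.2.0]octa-1,3,5-trien-7-one; 6 ethyl (triphenylphosphoranylidene)acetate
Product: 7 ethyl (2E)-(4,5-dimethoxybicyclo[4.2.0]octa-1,3,5-trien-7-ylidene)acetate (ester cis to the ring CH2, trans to the B-ring)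
Conditions: toluene, 90 °C; chromatographic removal of the minor Z isomer
Reagents that add atoms: none
Why: Wittig olefination of a strained, electrophilic four-ring ketone with a stabilised ylide, in which the ester should settle on the CH2 side, away from the C5 methoxy group, to give the E alkene.

**Step 3**
Reactants: 7 ethyl (2E)-(4,5-dimethoxybicyclo[4.2.0]octa-1,3,5-trien-7-ylidene)acetate
Product: 8 ethyl (3'S,7R)-4,5-dimethoxyspiro[bicyclo[4.2.0]octa-1,3,5-triene-7,2'-oxirane]-3'-carboxylate
Conditions: D-fructose-derived diacetate ketone (4,5-di-O-acetyl-1,2-O-isopropylidene-β-D-erythro-hexo-2,3-diulo-2,6-pyranose, 0.3 equiv), Oxone, NaHCO3, Bu4NHSO4 (cat.), MeCN–aq. Na2EDTA, 0 °C → rt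
Reagents that add atoms: Oxone (potassium peroxymonosulfate), [K+].[O-]S(=O)(=O)OO
Why: Shi asymmetric epoxidation of a trisubstituted (E)-enoate, in which syn oxygen transfer from the chiral dioxirane through the spiro transition state should attack the same face that turns (E)-cinnamates into (2S,3R)-glycidates and so set C7 as R and C3' as S (the L-series catalyst is used if the sense proves opposite).

**Step 4**
Reactants: 9 1,3,5-trimethoxybenzene; 8 ethyl (3'S,7R)-4,5-dimethoxyspiro[bicyclo[4.2.0]octa-1,3,5-triene-7,2'-oxirane]-3'-carboxylate
Product: 11 [(3'S,7R)-4,5-dimethoxyspiro[bicyclo[4.2.0]octa-1,3,5-triene-7,2'-oxiran]-3'-yl](2,4,6-trimethoxyphenyl)methanone, via 2,4,6-trimethoxyphenyllithium 10 (not isolated)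
Conditions: 9, n-BuLi (1.05 equiv), THF, 0 °C → rt; then added to 8, THF, −78 °C; H2O quench
Reagents that add atoms: none
Why: Directed ortho-lithiation between two methoxy groups followed by acyl substitution at the ester, where the di-ortho-substituted ketone resists a second addition and the low temperature should leave the oxirane and both stereocentres untouched.

**Step 5**
Reactants: 11 [(3'S,7R)-4,5-dimethoxyspiro[bicyclo[4.2.0]octa-1,3,5-triene-7,2'-oxiran]-3'-yl](2,4,6-trimethoxyphenyl)methanone
Product: 14 (7S)-2'-hydroxy-4,5,5',7'-tetramethoxyspiro[bicyclo[4.2.0]octa-1,3,5-triene-7,3'-chroman]-4'-one (lactol, both C2 epimers), via keto aldehyde 12 (not isolated), via phenol aldehyde 13 (not isolated)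
Conditions: BF3·OEt2 (0.3 equiv), CH2Cl2, −78 → −20 °C; then BCl3 (1.3 equiv), −78 → 0 °C; pH 7 buffer quench
Reagents that add atoms: none
Why: BF3 activates the oxirane oxygen, the tertiary benzylic bond between the future C3 and oxygen lengthens (assisted by the ortho-methoxy B-ring), and the aroyl group migrates from the future C2 to the rear lobe of the future C3 to give keto aldehyde 12; this is the Lewis acid 1,2-acyl shift of β,β-disubstituted α,β-epoxy aryl ketones (House–Meinwald type, the chemistry behind the chalcone epoxide route to isoflavones). The quaternary stereocentre is controlled by the oxirane, because migration occurs anti to the leaving oxygen, so (7R)-11 should give (7S)-12 by inversion, and the strain of an sp2 cation in the four-membered ring should disfavour a free carbocation that would erode this transfer. BCl3 then binds the ketone oxygen and one ortho methoxy group in a six-membered chelate and chloride removes that methyl group (the standard ortho-selective demethylation of o-methoxyaryl ketones); the two ortho methoxy groups are equivalent by rotation about the aryl–carbonyl bond, so either one leads to 13. On quench the phenol oxygen adds to the formyl carbon in a 6-exo-trig closure that forms the six-membered pyranone ring of 14, whose C2 hydroxyl configuration is not controlled and is erased in step 6. The step needs cleavage at the benzylic carbon rather than at the oxirane CH (an α-acyl cation is disfavoured), acyl rather than hydride migration (the normal order for epoxy ketones), no oxygen trapping at the future C3 (the phenol is still a methyl ether and BF3 carries no nucleophilic counter-ion) and a single demethylation (limited BCl3, with boron locked in the first chelate).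

**Step 6**
Reactants: 14 (7S)-2'-hydroxy-4,5,5',7'-tetramethoxyspiro[bicyclo[4.2.0]octa-1,3,5-triene-7,3'-chroman]-4'-one
Product: 15 (7S)-4,5,5',7'-tetramethoxyspiro[bicyclo[4.2.0]octa-1,3,5-triene-7,3'-chroman]-4'-one (target)
Conditions: Et3SiH (3 equiv), TMSOTf (0.3 equiv), CH2Cl2, −40 → 0 °C
Reagents that add atoms: none
Why: Ionic lactol reduction in which the C2 hydroxyl is ionised to the O1-stabilised cyclic oxocarbenium ion and trapped by silane hydride with the O1–C2 bond intact, while the C4 ketone is neopentyl, flanked by the C5 methoxy group and a poor hydride acceptor, and the quaternary C3 cannot epimerise.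

**Compound list**

1 | 1-bromo-2,3-dimethoxybenzene | COc1cccc(Br)c1OC | starting material
2 | 1,1-diethoxyethene | C=C(OCC)OCC | starting material
3 | 3,4-dimethoxybenzyne | COC1=C(OC)C#CC=C1 | intermediate
4 | 7,7-diethoxy-4,5-dimethoxybicyclo[4.2.0]octa-1,3,5-triene | CCOC1(OCC)Cc2ccc(OC)c(OC)c21 | intermediate
5 | 4,5-dimethoxybicyclo[4.2.0]octa-1,3,5-trien-7-one | O=C1Cc2ccc(OC)c(OC)c21 | intermediate
6 | ethyl (triphenylphosphoranylidene)acetate | CCOC(=O)C=P(c1ccccc1)(c1ccccc1)c1ccccc1 | starting material
7 | ethyl (2E)-(4,5-dimethoxybicyclo[4.2.0]octa-1,3,5-trien-7-ylidene)acetate | CCOC(=O)/C=C1\Cc2ccc(OC)c(OC)c21 | intermediate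
8 | ethyl (3'S,7R)-4,5-dimethoxyspiro[bicyclo[4.2.0]octa-1,3,5-triene-7,2'-oxirane]-3'-carboxylate | CCOC(=O)[C@H]1O[C@@]12Cc3ccc(OC)c(OC)c32 | intermediate
9 | 1,3,5-trimethoxybenzene | COc1cc(OC)cc(OC)c1 | starting material
10 | 2,4,6-trimethoxyphenyllithium | [Li]c1c(OC)cc(OC)cc1OC | intermediate
11 | [(3'S,7R)-4,5-dimethoxyspiro[bicyclo[4.2.0]octa-1,3,5-triene-7,2'-oxiran]-3'-yl](2,4,6-trimethoxyphenyl)methanone | COc1cc(OC)c(C(=O)[C@H]2O[C@@]23Cc4ccc(OC)c(OC)c43)c(OC)c1 | intermediate
12 | (7S)-4,5-dimethoxy-7-(2,4,6-trimethoxybenzoyl)bicyclo[4.2.0]octa-1,3,5-triene-7-carbaldehyde | COc1cc(OC)c(C(=O)[C@@]2(C=O)Cc3ccc(OC)c(OC)c32)c(OC)c1 | intermediate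
13 | (7S)-7-(2-hydroxy-4,6-dimethoxybenzoyl)-4,5-dimethoxybicyclo[4.2.0]octa-1,3,5-triene-7-carbaldehyde (boron-bound until the quench) | COc1cc(O)c(C(=O)[C@@]2(C=O)Cc3ccc(OC)c(OC)c32)c(OC)c1 | intermediate
14 | (7S)-2'-hydroxy-4,5,5',7'-tetramethoxyspiro[bicyclo[4.2.0]octa-1,3,5-triene-7,3'-chroman]-4'-one, C2 epimers | COc1cc(OC)c2c(c1)OC(O)[C@@]1(Cc3ccc(OC)c(OC)c31)C2=O | intermediate
15 | (7S)-4,5,5',7'-tetramethoxyspiro[bicyclo[4.2.0]octa-1,3,5-triene-7,3'-chroman]-4'-one | COc1cc(OC)c2c(c1)OC[C@@]1(Cc3ccc(OC)c(OC)c31)C2=O | target

**Step count**

Total step count: 6. Longest linear sequence: 6 (1 → 5 → 7 → 8 → 11 → 14 → 15).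

**Steps most likely to fail**

Step 5.
- Ionisation of the benzylic C–O bond may run ahead of the acyl shift, which would cost stereochemical fidelity.
- Hydride may migrate in place of the aroyl group.
- A second chelation-driven demethylation may occur at the remaining ortho methoxy group.
- The formyl group may be lost during the quench.

The fallback replaces the methyl mask by an acetal mask that leaves as a stabilised cation. One non-nucleophilic Lewis acid then does everything and no chloride source is present. It sets out from 8. 3,5-Dimethoxyphenol is converted (MOMCl, iPr2NEt, CH2Cl2) into 1,3-dimethoxy-5-(methoxymethoxy)benzene F1. This is lithiated (n-BuLi, THF, 0 °C) between the OMOM and OMe groups to [2,4-dimethoxy-6-(methoxymethoxy)phenyl]lithium F2, which is added to 8 at −78 °C to give the MOM-protected epoxy ketone F3. BF3·OEt2 in CH2Cl2 at −78 °C should trigger the same acyl shift. The MOM-bearing oxygen then adds to the activated formyl group and expels the methoxymethyl cation. Aqueous work-up comes back to the route at 14.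

Step 6.
- Ionisation of the lactol may be slow, because O1 is a vinylogous ester oxygen.
- Hydride may instead be delivered to the open-chain formyl tautomer or to the C4 carbonyl.

The fallback moves the cation-stabilising role from oxygen to sulfur and removes the heteroatom reductively. It sets out from 14. Thiophenol with catalytic TsOH in CH2Cl2 should give, through a sulfur-stabilised thionium ion that the phenol oxygen traps, the 2'-phenylthio O,S-acetal F4. Desulfurisation with acetone-deactivated Raney nickel in EtOH at rt comes back to the route at 15.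

Step 4.
- The aryllithium may deprotonate the oxirane C–H next to the ester.
- The aryllithium may open the oxirane in competition with acyl substitution.

The fallback reverses the order, so that the organolithium never meets the oxirane. It sets out from 7. Addition of 10 to 7 at −78 °C should give the (E)-enone F5 by 1,2-addition, since the β,β-disubstituted terminus blocks conjugate addition. The same chiral dioxirane epoxidation, now applied to F5 and following the same facial model, comes back to the route at 11.

**Further compounds**

F1 | step 5 | 1,3-dimethoxy-5-(methoxymethoxy)benzene | COCOc1cc(OC)cc(OC)c1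
F2 | step 5 | [2,4-dimethoxy-6-(methoxymethoxy)phenyl]lithium | [Li]c1c(OC)cc(OC)cc1OCOC
F3 | step 5 | [(3'S,7R)-4,5-dimethoxyspiro[bicyclo[4.2.0]octa-1,3,5-triene-7,2'-oxiran]-3'-yl][2,4-dimethoxy-6-(methoxymethoxy)phenyl]methanone | COCOc1cc(OC)cc(OC)c1C(=O)[C@H]1O[C@@]12Cc3ccc(OC)c(OC)c32
F4 | step 6 | 4,5,5',7'-tetramethoxy-2'-(phenylsulfanyl)spiro[bicyclo[4.2.0]octa-1,3,5-triene-7,3'-chroman]-4'-one, spiro carbon arranged in space as in 15 (descriptor R because sulfur raises the rank of C2), C2 epimers | COc1cc(OC)c2c(c1)OC(Sc1ccccc1)[C@@]1(Cc3ccc(OC)c(OC)c31)C2=O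
F5 | step 4 | (2E)-2-(4,5-dimethoxybicyclo[4.2.0]octa-1,3,5-trien-7-ylidene)-1-(2,4,6-trimethoxyphenyl)ethanone | COc1cc(OC)c(C(=O)/C=C2\Cc3ccc(OC)c(OC)c32)c(OC)c1
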